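Take the first step as finished and reckon with the G it leaves free.

| setting | beta | eta | epsilon | amber | grey | violet |
|---|---|---|---|---|---|---|
| Z | 0.10 M | 0.10 M | 0.10 M | 0.10 M | 0.10 M | 0.10 M |
| G | 0.12 M | 0.27 M | 0.38 M | 0.150 M | 0.200 M | 0.400 M |
| remark | run made earlier | run made earlier | run made earlier |  |  |  |
| time |  |  |  | 4.0 min | 4.0 min | 4.0 min |

| run | time / min | L / % | X / % |
|---|---|---|---|
| beta | 0.500 | 66 | 0 |
| beta | 1.00 | 78 | 1 |
| beta | 1.50 | 82 | 0 |
| beta | 2.50 | 76 | 1 |
| beta | 3.00 | 80 | 2 |
| eta | 0.250 | 75 | 3 |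
| eta | 0.417 | 88 | 0 |
| eta | 0.833 | 83 | 1 |
| eta | 1.33 | 76 | 5 |
| eta | 3.00 | 60 | 0 |
| epsilon | 0.250 | 84 | 2 |
| epsilon | 0.417 | 86 | 0 |
| epsilon | 0.833 | 76 | 3 |
| epsilon | 1.33 | 66 | 1 |
| epsilon | 3.00 | 44 | 1 |

(standard deviation of a reading: 2 percentage points)



- final L, as a percentage of the Z charged, for each flask in turn (amber, grey, violet)

**Spare G.** In the eta run L reads highest at 0.417 min, while its fall from 0.833 min to 3.00 min gives a decay rate of 0.150 min⁻¹, a lifetime of 6.68 min, so L forms much sooner than it decays and I treat the two one after the other. Z is the limiting reagent of the first step, and each Z takes one G, so for violet the spare G, s, is 0.300 M, the charge of G minus the charge of Z.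

**First estimate.** Eta has s = 0.170 M; epsilon has 0.280 M and decays at 0.252 min⁻¹. Rate over s gives 0.0147 M⁻¹ s⁻¹ and 0.0150 M⁻¹ s⁻¹, so I take L as pseudo-first-order with rate κs, κ being the eta value. Epsilon, read back to zero time, gives 93.8%. My reckoning at 4.0 min is then 78.6% for amber, 65.9% for grey and 32.5% for violet.

**Two objections.** But s wears down as L reacts. Between 0.833 min and 3.00 min the epsilon readings of L fall by 0.0320 M, and that thinning already lies inside the rate I read, at an s close to violet's, so I let violet stand. The beta run is worse: the same formula gives 88.9% at 3.00 min, the reading is 80%, and the gap of 8.9 percentage points stands against a scatter of 2 points. At small s some Z seems to stay unconverted, so I commit to amber below my figure.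

**The forecast.** It says 79%, 68% and 32%, on the ground “That scales with leftover G”. My amber stands below its figure; my grey and violet stand beside its figures.

**The flasks.** They give 75.4%, 66.7% and 33.1%.

    Z + G ⇌ J + L (K = 32.0, k = 0.530 M⁻¹ s⁻¹)
    L + G ⇌ J + X (K = 0.670, k = 0.0220 M⁻¹ s⁻¹)
    X + G ⇌ J + Q (K = 3.90, k = 1.00 M⁻¹ s⁻¹)
    J + X → E (k = 0.0530 M⁻¹ s⁻¹)
    X + G → D (k = 0.570 M⁻¹ s⁻¹)

**Worn spare.** Grey has s = 0.100 M, but at 4.00 min its free G is 0.0528 M, about half of that. This wearing away of G, together with the early hour of the reading, is part of what holds grey's L at 66.7%: without the wearing grey's L stands at 37.4%, and at 40.0 min it stands at 27.2%. In violet, of the s of 0.300 M, the free G at 4.00 min is 0.174 M, and L stands at 33.1%.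

(The data were computed for substances that don't exist; the scatter is artificial.)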